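The data are simulated from invented constants.

The green run cannot have stopped for want of material: product levels at 6.3 % of the charge, so 93.7 % of it is not product, and the solid reads 0 %. I leave open what levels each run, and ask how far a flask gets.

| setting | green | red | north-east | north-west |
|---|---|---|---|---|
| solid substrate | 0.040 M | 0.12 M | 0.060 M | 0.20 M |
| free enzyme | 0.027 mol% | 0.027 mol% | 0.027 mol% | 0.027 mol% |
| temperature | 25 °C | 40 °C | 50 °C | 30 °C |
| remark | run made earlier | run made earlier |  |  |
| time |  |  | 30 d | 8.0 d |

| run | time / d | product / % | solid substrate / % |
|---|---|---|---|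
| green | 1.25 | 4.0 | 0.3 |
| green | 2.50 | 5.2 | 0.4 |
| green | 4.00 | 6.1 | 0.2 |
| green | 5.00 | 6.3 | 0 |
| green | 6.00 | 6.1 | 0.4 |
| green | 8.00 | 6.3 | 0 |
| red | 0.833 | 6.9 | 0 |
| red | 1.67 | 11.4 | 0.1 |
| red | 2.50 | 14.9 | 0.1 |
| red | 3.00 | 15.8 | 0 |
| red | 4.00 | 17.9 | 0 |
| red | 5.00 | 18.5 | 0 |

(readings scatter by 0.3 percentage points)

- solid substrate is a solid; its amount is given per volume of the solution
- the numbers in the tables scatter by 0.3 percentage points (one standard deviation)
- on the list of suspects stand: solid substrate <-> starting material; free enzyme -> unfolded enzyme; 2 free enzyme -> spent catalyst; starting material + free enzyme -> product + free enzyme; starting material <-> dormant form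
- at the start none of the solid substrate is in solution
- what has only dissolved of solid substrate counts as not reacted
- where the amount of solid substrate changes, what is given in equivalents or mol% on it follows

- which one finishes higher in amount of product, in percent of the solid substrate charged ("neither" within 2 percentage points) (north-east / north-west / neither)
- amount of product at the end, in percent of the solid substrate charged, north-east
- amount of product at the end, in percent of the solid substrate charged, north-west

I work this out from each run separately. The last green reading gives a final product fraction per molar of solid substrate charged of 1.57 M⁻¹, and the last red reading gives 1.54 M⁻¹. I keep their mean as the capacity, the final fraction of the charge turned to product per molar of solid substrate charged: 1.56 M⁻¹. The two ways agree, but the check is not clean, since red changes charge and temperature together and still gains 0.6 percentage points between its last two readings. I commit to 9.35 % for north-east and 31.2 % for north-west. I take 8.0 d as long enough, since it is longer than the 5.00 d by which green lies flat.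

The forecast also names north-west, with 11.5 % (7 % to 16 %) for north-east and 28 % (20 % to 34 %) for north-west, holding that “the plateau is set by enzyme lifetime”. Its north-east figure is higher than mine, and its north-west figure is lower.

The flasks give 6.26 % for north-east and 21.9 % for north-west, so north-west finishes higher.

    solid substrate ⇌ starting material, rate k1*(cs1 - [starting material]) while solid is left; crystals form when [starting material] > cs1 (solubility = 0.190 M, k = 0.0427 h⁻¹)
    free enzyme → unfolded enzyme (k = 6.93 × 10⁻⁴ h⁻¹, Ea = 195 kJ mol⁻¹)
    2 free enzyme → spent catalyst (k = 1220 M⁻¹ h⁻¹, Ea = 52.0 kJ mol⁻¹)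
    starting material + free enzyme → product + free enzyme, rate k4*[starting material]^2*[free enzyme]/(1 + ([starting material]/Kh4)^2) (0.129 M, k = 11700 M⁻² h⁻¹, Ea = 46.0 kJ mol⁻¹)
    starting material ⇌ dormant form (K = 2.10, k = 0.0388 h⁻¹, Ea = 94.0 kJ mol⁻¹, ΔH = −72.0 kJ mol⁻¹)
    (constants at 30 °C)

North-east has come to rest: product reads 6.26 % at 15.0 d and 6.26 % at 300 d, with free enzyme at 0 %, and that rest lies below the capacity's 9.35 %. North-west has not: at 8.00 d free enzyme still stands at 3.55 %. Its neighbour with 0.080 M of solid substrate reads 14.0 % at 8.00 d, against 12.5 % from the capacity. Left until 80.0 d, north-west climbs from 21.9 % to 30.2 %, against the capacity's 31.2 %.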